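**Retrosynthetic overview**
- The target comes from a silyl-protected labd-7-en-3β-ol by desilylation and diacetylation, and that from an 11-carboxy acid by reductive decarboxylation; the carboxyl only carries the side chain into the key step.
- Key step: Ireland–Claisen [3,3] rearrangement of a 7β-allylic ester (Δ8(9)) forms the C9–C11 bond, sets C9 and leaves C7=C8. The acyl part is the C6 acid cut from (S)-citronellol (C13 bought).
- The allylic alcohol comes from the ring-B enone by epoxidation and Wharton transposition; Mitsunobu esterification inverts C7 to β.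
- trans-Decalin: ring B is bought as (R)-carvone (C5). C10 is set by two anti alkylations (methyl, then cyanoethyl), ring A by radical cyclisation of the isopropenyl group onto the nitrile, C3 by ketone reduction.
- Ring order: B (bought), then A; the side chain is attached after both rings exist.

Assumption: bicyclic compounds carry labdane ring numbers (C1–C10; methyls on C4, C8, C10; α = face opposite the C10 methyl); (R)-(−)-carvone and (S)-(−)-citronellol are bought enantiopure. The route is designed on paper and has not been run.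

**Route**

Step 1
Reactants: 1 (R)-(−)-carvone
Product: 2 (5R)-2,6-dimethyl-5-(prop-1-en-2-yl)cyclohex-2-en-1-one (6-methylcarvone; C6 epimers)
Conditions: LDA, THF, −78 °C; MeI, −78 → 0 °C
Reagents that add atoms: iodomethane, CI
Why: LDA removes the α′-proton kinetically and the cross-conjugated enolate is methylated (enolate alkylation); the new C6 centre is an epimer mixture that is erased when this carbon is enolised again in step 2.

Step 2
Reactants: 2 6-methylcarvone
Product: 3 3-[(1S,6S)-1,3-dimethyl-2-oxo-6-(prop-1-en-2-yl)cyclohex-3-en-1-yl]propanenitrile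
Conditions: LDA, THF, −78 °C; CH2=CHCN, t-BuOH, −78 °C; AcOH
Reagents that add atoms: acrylonitrile, C=CC#N
Why: The tetrasubstituted lithium enolate adds to acrylonitrile (Michael addition) on the face anti to the neighbouring isopropenyl group, which fixes the quaternary centre (future C10, methyl β) from the bought centre, while t-BuOH protonates the nitrile anion before it can add back to the enone.

Step 3
Reactants: 3 cyanoethyl enone
Product: 5 (4aS,8aS)-2,5,5,8a-tetramethyl-4,4a,5,7,8,8a-hexahydronaphthalene-1,6-dione (4,4,8,10-tetramethyl-trans-decal-7-ene-3,9-dione), via cyclic ketimine 4 (not isolated)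
Conditions: Fe(acac)3 (cat.), PhSiH3, EtOH, 60 °C; then 1 M HCl, THF, rt
Reagents that add atoms: water, O
Why: Metal-hydride hydrogen-atom transfer to the isopropenyl group gives a tertiary radical that closes 6-exo onto the nitrile (radical cyclisation), forming ring A with the gem-dimethyl carbon; the fusion is trans because C5 and C10 are already set, and the imine is hydrolysed on work-up.

Step 4
Reactants: 5 enedione
Product: 6 (4aS,6S,8aS)-6-hydroxy-2,5,5,8a-tetramethyl-4a,5,6,7,8,8a-hexahydronaphthalen-1(4H)-one (3β-hydroxy enone)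
Conditions: NaBH4, MeOH, −40 °C
Reagents that add atoms: none
Why: Borohydride reduces the saturated C3 ketone faster than the doubly hindered conjugated C9 ketone, and hydride enters axially from the α-face (away from the axial 4β and 10β methyls) to give the equatorial 3β-alcohol.

Step 5
Reactants: 6 3β-hydroxy enone
Product: 7 7α,8α-epoxy-3β-hydroxy-4,4,8,10-tetramethyl-trans-decalin-9-one
Conditions: 30% H2O2, NaOH (cat.), MeOH, 0 °C
Reagents that add atoms: hydrogen peroxide, OO
Why: Weitz–Scheffer nucleophilic epoxidation: hydroperoxide adds axially to C7 from the α-face of the rigid enone and the enolate closes to the 7α,8α-epoxide.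

Step 6
Reactants: 7 epoxy ketone
Product: 9 (3S,5R,7R,10R)-4,4,8,10-tetramethyl-trans-decal-8(9)-ene-3β,7α-diol, via epoxy hydrazone 8 (not isolated)
Conditions: N2H4·H2O, AcOH (cat.), MeOH, 0 °C → rt
Reagents that add atoms: none
Why: Wharton transposition: the epoxy hydrazone fragments with loss of N2 to the transposed allylic alcohol, and the C7–O bond (α) is not touched.

Step 7
Reactants: 10 (S)-(−)-citronellol
Product: 11 tert-butyl{[(3S)-3,7-dimethyloct-6-en-1-yl]oxy}dimethylsilane
Conditions: TBSCl, imidazole, DMF, rt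
Reagents that add atoms: tert-butyldimethylsilyl chloride, CC(C)(C)[Si](C)(C)Cl
Why: Standard silylation of the primary alcohol; the bought stereocentre (future C13) is not involved.

Step 8
Reactants: 11 citronellyl silyl ether
Product: 12 (4S)-6-[(tert-butyldimethylsilyl)oxy]-4-methylhexanoic acid
Conditions: RuCl3·xH2O (cat.), NaIO4, MeCN/CCl4/H2O, rt
Reagents that add atoms: sodium periodate, [Na+].[O-]I(=O)(=O)=O; water, O
Why: Catalytic RuO4 cleaves the trisubstituted alkene to the carboxylic acid and acetone (oxidative cleavage) without touching the remote stereocentre.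

Step 9
Reactants: 9 3β,7α-diol + 12 silyloxy acid
Product: 13 (3S,5R,7S,10R)-3-hydroxy-4,4,8,10-tetramethyl-trans-decal-8(9)-en-7-yl (4S)-6-[(tert-butyldimethylsilyl)oxy]-4-methylhexanoate (7β-ester)
Conditions: PPh3, DIAD, THF, 0 °C → rt
Reagents that add atoms: none
Why: Mitsunobu esterification: the carboxylate displaces the activated allylic 7α-oxyphosphonium by SN2 and inverts C7 to the 7β-ester, while the neopentyl 3β-hydroxyl is too hindered to react.

Step 10
Reactants: 13 7β-allylic ester
Product: 16 (13S)-15-[(tert-butyldimethylsilyl)oxy]-3β-hydroxylabd-7-ene-11-carboxylic acid (CO2H on C11; C11 epimers), via silyl ketene acetal 14 (not isolated), via bis-silylated rearranged acid 15 (not isolated)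
Conditions: TMSCl, Et3N, LDA (3.5 equiv), THF, −78 °C → 60 °C; then 1 M HCl
Reagents that add atoms: none
Why: Ireland–Claisen [3,3]-sigmatropic rearrangement of the silyl ketene acetal forms the C9–C11 bond suprafacially on the β-face where the C7–O bond stood, which sets C9 (9α-H) and moves the double bond to C7=C8; the C11 centre is a mixture that is removed in step 11.

Step 11
Reactants: 16 C11 carboxylic acid
Product: 18 (13S)-15-[(tert-butyldimethylsilyl)oxy]labd-7-en-3β-ol, via Barton ester 17 (not isolated)
Conditions: N-hydroxypyridine-2-thione, DCC, DMAP (cat.), CH2Cl2, dark, rt; then t-BuSH (excess), hν, rt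
Reagents that add atoms: none
Why: Barton reductive decarboxylation: the thiohydroxamate ester fragments under light to the C11 radical, which excess thiol quenches faster than any homoallyl rearrangement, removing the carrier carbon and the C11 centre without touching C9.

Step 12
Reactants: 18 silyl ether alcohol
Product: 20 (13S)-labd-7-ene-3β,15-diyl diacetate (3S,5R,9S,10R,13S; CNP0251773.1), via diol 19 (not isolated)
Conditions: HF·pyridine, THF, rt; then Ac2O, pyridine, DMAP, rt
Reagents that add atoms: acetic anhydride, CC(=O)OC(C)=O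
Why: Fluoride cleaves the silyl ether and DMAP-catalysed acylation esterifies the primary and the hindered 3β-hydroxyl with retention, giving the target.

**Compound list**

1 | (R)-(−)-carvone | CC1=CC[C@@H](C(C)=C)CC1=O | starting material
2 | (5R)-2,6-dimethyl-5-(prop-1-en-2-yl)cyclohex-2-en-1-one (C6 epimers) | CC1=CC[C@@H](C(C)=C)C(C)C1=O | intermediate
3 | 3-[(1S,6S)-1,3-dimethyl-2-oxo-6-(prop-1-en-2-yl)cyclohex-3-en-1-yl]propanenitrile | N#CCC[C@]1(C)C(=O)C(C)=CC[C@H]1C(C)=C | intermediate
4 | 3-imino-4,4,8,10-tetramethyl-trans-decal-7-en-9-one (cyclic ketimine) | O=C1C(C)=CC[C@H]2C(C)(C)C(=N)CC[C@]12C | intermediate (not isolated)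
5 | (4aS,8aS)-2,5,5,8a-tetramethyl-4,4a,5,7,8,8a-hexahydronaphthalene-1,6-dione | O=C1C(C)=CC[C@H]2C(C)(C)C(=O)CC[C@]12C | intermediate
6 | (4aS,6S,8aS)-6-hydroxy-2,5,5,8a-tetramethyl-4a,5,6,7,8,8a-hexahydronaphthalen-1(4H)-one | O=C1C(C)=CC[C@H]2C(C)(C)[C@@H](O)CC[C@]12C | intermediate
7 | 7α,8α-epoxy-3β-hydroxy-4,4,8,10-tetramethyl-trans-decalin-9-one | O=C1[C@]3(C)O[C@@H]3C[C@H]2C(C)(C)[C@@H](O)CC[C@]12C | intermediate
8 | hydrazone of 7 (C9=N–NH2) | NN=C1[C@]3(C)O[C@@H]3C[C@H]2C(C)(C)[C@@H](O)CC[C@]12C | intermediate (not isolated)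
9 | (3S,5R,7R,10R)-4,4,8,10-tetramethyl-trans-decal-8(9)-ene-3β,7α-diol | C1=C(C)[C@H](O)C[C@H]2C(C)(C)[C@@H](O)CC[C@]12C | intermediate
10 | (S)-(−)-citronellol | OCC[C@@H](C)CCC=C(C)C | starting material
11 | tert-butyl{[(3S)-3,7-dimethyloct-6-en-1-yl]oxy}dimethylsilane | CC(C)(C)[Si](C)(C)OCC[C@@H](C)CCC=C(C)C | intermediate
12 | (4S)-6-[(tert-butyldimethylsilyl)oxy]-4-methylhexanoic acid | CC(C)(C)[Si](C)(C)OCC[C@@H](C)CCC(=O)O | intermediate
13 | (3S,5R,7S,10R)-3-hydroxy-4,4,8,10-tetramethyl-trans-decal-8(9)-en-7-yl (4S)-6-[(tert-butyldimethylsilyl)oxy]-4-methylhexanoate | C1=C(C)[C@@H](OC(=O)CC[C@H](C)CCO[Si](C)(C)C(C)(C)C)C[C@H]2C(C)(C)[C@@H](O)CC[C@]12C | intermediate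
14 | trimethylsilyl ketene acetal of 13 with 3-OTMS | C1=C(C)[C@@H](OC(O[Si](C)(C)C)=CC[C@H](C)CCO[Si](C)(C)C(C)(C)C)C[C@H]2C(C)(C)[C@@H](O[Si](C)(C)C)CC[C@]12C | intermediate (not isolated)
15 | trimethylsilyl ester of 16 with 3-OTMS | CC(C)(C)[Si](C)(C)OCC[C@@H](C)CC(C(=O)O[Si](C)(C)C)[C@H]1C(C)=CC[C@H]2C(C)(C)[C@@H](O[Si](C)(C)C)CC[C@]12C | intermediate (not isolated)
16 | (13S)-15-[(tert-butyldimethylsilyl)oxy]-3β-hydroxylabd-7-ene-11-carboxylic acid (C11 epimers) | CC(C)(C)[Si](C)(C)OCC[C@@H](C)CC(C(=O)O)[C@H]1C(C)=CC[C@H]2C(C)(C)[C@@H](O)CC[C@]12C | intermediate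
17 | 2-thioxopyridin-1(2H)-yl ester of 16 (Barton ester) | CC(C)(C)[Si](C)(C)OCC[C@@H](C)CC(C(=O)On3ccccc3=S)[C@H]1C(C)=CC[C@H]2C(C)(C)[C@@H](O)CC[C@]12C | intermediate (not isolated)
18 | (13S)-15-[(tert-butyldimethylsilyl)oxy]labd-7-en-3β-ol | CC(C)(C)[Si](C)(C)OCC[C@@H](C)CC[C@H]1C(C)=CC[C@H]2C(C)(C)[C@@H](O)CC[C@]12C | intermediate
19 | (13S)-labd-7-ene-3β,15-diol | OCC[C@@H](C)CC[C@H]1C(C)=CC[C@H]2C(C)(C)[C@@H](O)CC[C@]12C | intermediate (not isolated)
20 | (13S)-labd-7-ene-3β,15-diyl diacetate (CNP0251773.1) | CC(=O)OCC[C@@H](C)CC[C@H]1C(C)=CC[C@H]2C(C)(C)[C@@H](OC(C)=O)CC[C@]12C | target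

**Step count and risks**

Total steps: 12. Longest linear sequence: 10 (steps 1–6 and 9–12 from carvone); the side-chain acid takes 2 steps (7–8).

The three steps most likely to fail:

Step 2 (mono-Michael addition). The nitrile anion may add back to the enone (bicyclo[2.2.2]octanone) or oligomerise acrylonitrile. The fallback sets out from 2 and comes back at 3. The lithium enolate of 2 is C-allylated with allyl bromide, with the same anti approach, to give 6-allyl-6-methylcarvone F1. Only the monosubstituted vinyl group is hydroborated with disiamylborane and oxidised (NaBO3) to the primary alcohol F2. This is converted in one pot to nitrile 3 (TEMPO cat., PhI(OAc)2, NH4OAc, MeCN/H2O).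

Step 3 (radical closure onto the nitrile). The 6-exo addition of a tertiary radical to C≡N is slow and may lose to simple reduction of the alkene. The fallback sets out from 3 and comes back at 5. Markovnikov addition of HBr (HBr/AcOH, 0 °C) to the isopropenyl group gives the tertiary bromide F3. Slow addition of Bu3SnH/AIBN (benzene, 80 °C) then generates the radical by bromine abstraction in a chain process at low hydride concentration. It closes to ketimine 4, which is hydrolysed to 5.

Step 6 (Wharton transposition). Hydrazone formation at a ketone flanked by two fully substituted carbons may be slow, and yields of this reaction vary. The fallback sets out from 6 and comes back at 13, so 7, 8, 9 and the Mitsunobu inversion are bypassed. Luche reduction (NaBH4, CeCl3, MeOH, −78 °C; hydride from the α-face) gives the 9β-allylic alcohol F4. Catalytic O3ReOSiPh3 (Et2O, 0 °C) moves the hydroxyl suprafacially to the less hindered position, giving the 7β-allylic alcohol F5. Steglich esterification of F5 with 12 (DCC, DMAP, CH2Cl2) acylates the allylic hydroxyl with retention to give 13.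

**Further compounds**

F1 | step 2 | (5S,6S)-6-allyl-2,6-dimethyl-5-(prop-1-en-2-yl)cyclohex-2-en-1-one | C=CC[C@]1(C)C(=O)C(C)=CC[C@H]1C(C)=C
F2 | step 2 | (5S,6S)-6-(3-hydroxypropyl)-2,6-dimethyl-5-(prop-1-en-2-yl)cyclohex-2-en-1-one | OCCC[C@]1(C)C(=O)C(C)=CC[C@H]1C(C)=C
F3 | step 3 | 3-[(1S,6R)-6-(2-bromopropan-2-yl)-1,3-dimethyl-2-oxocyclohex-3-en-1-yl]propanenitrile | N#CCC[C@]1(C)C(=O)C(C)=CC[C@H]1C(C)(C)Br
F4 | step 6 | 4,4,8,10-tetramethyl-trans-decal-7-ene-3β,9β-diol | O[C@H]1C(C)=CC[C@H]2C(C)(C)[C@@H](O)CC[C@]12C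
F5 | step 6 | 4,4,8,10-tetramethyl-trans-decal-8(9)-ene-3β,7β-diol | C1=C(C)[C@@H](O)C[C@H]2C(C)(C)[C@@H](O)CC[C@]12C
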